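The readings were generated by integration with made-up constants; noise was put on by code.

I decided to spend no material on alder or larch until the three earlier runs had been reckoned by hand.

common to all: starting material 10 mM

| charge | reagent | remark | time |
|---|---|---|---|
| east | 23 mM | run made earlier |  |
| south-west | 31 mM | run made earlier |  |
| north-west | 40 mM | run made earlier |  |
| alder | 20.0 mM |  | 10 min |
| larch | 50.0 mM |  | 10 min |

| run | time / min | intermediate / % | starting material / % | product / % |
|---|---|---|---|---|
| east | 1.33 | 3.0 | 92.4 | 2.5 |
| east | 3.00 | 5.9 | 86.6 | 7.2 |
| east | 4.00 | 6.8 | 82.4 | 11.3 |
| east | 6.00 | 6.1 | 76.9 | 18.6 |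
| east | 8.00 | 6.1 | 70.0 | 25.6 |
| south-west | 1.33 | 6.8 | 89.8 | 2.0 |
| south-west | 3.00 | 7.2 | 82.5 | 8.7 |
| south-west | 4.00 | 8.4 | 76.7 | 14.3 |
| south-west | 6.00 | 7.5 | 66.4 | 25.1 |
| south-west | 8.00 | 4.5 | 60.3 | 31.2 |
| north-west | 1.33 | 6.8 | 87.8 | 2.7 |
| north-west | 3.00 | 9.9 | 75.2 | 12.6 |
| north-west | 4.00 | 9.9 | 72.0 | 19.4 |
| north-west | 6.00 | 7.7 | 61.1 | 28.8 |
| north-west | 8.00 | 6.5 | 53.9 | 39.4 |

(scatter of a reading: 1 percentage point)



* which of these there is most of at the end, counted by the starting material in it, alder (product / starting material / intermediate)
* which of these there is most of at the end, counted by the starting material in it, larch (product / starting material / intermediate)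
* how much there is at the end of the one of these that leads, in percent of the starting material charged: alder
* how much there is at the end of the one of these that leads, in percent of the starting material charged: larch

My zero of the scale was the plainest case, a pseudo-first-order loss in which equal reagent-minutes, [reagent] times time, leave equal shares of starting material. I took −ln(share left) at each run's last reading, divided it by charged [reagent] times time, and the average read 1.97 M⁻¹ min⁻¹. So my first estimate of what stood after 10 min was 67.4 % starting material in alder and 37.3 % in larch.

Next came the intermediate. In the north-west run, the rise of product from 4.00 min to 8.00 min, divided by the intermediate read at 6.00 min, gave a use of 0.649 min⁻¹. Taking its level as making over use, I put it at 4.09 % in alder and 5.66 % in larch.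

The weak link was charged [reagent], which falls as it reacts. Assuming one for one, I reckoned that alder lost a larger share of its reagent charge than larch. So I redid the runs with mean [reagent] over each run, and this gave the dose constant, the share-logarithm lost per reagent-minute, 2.10 M⁻¹ min⁻¹. I committed to starting material leading alder at 68.0 %, and to product leading larch at 57.0 %, with 37.4 % starting material beside it.

The forecast named starting material for alder at 68 % and product for larch at 56 %, a little under my larch figure, noting of the loss “That is proportional to reagent”.

The flasks gave starting material at 68.5 % in alder and product at 55.6 % in larch, where 37.6 % starting material stood against my 37.4 %.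

    intermediate → product (k = 0.590 min⁻¹)
    reagent + by-product ⇌ idle adduct, settled at all times (K = 8500 M⁻¹)
    starting material + reagent → intermediate + by-product (k = 2.30 M⁻¹ min⁻¹)

The dose constant also served a neighbour of alder charged with 34 mM reagent: it gave 51.5 % starting material, and that flask held 52.0 %. Neither asked flask had come to rest at 10 min: alder still held 68 % and larch 38 % of their starting material. For ten times the time, the dose constant with a mean [reagent] of 15.0 mM, taken one for one, gave alder 4.28 %, but alder held 17.5 % starting material and 82.3 % product, with unbound reagent at 18.7 % of its charge. Larch then held 99.9 % product and 0.0600 % starting material.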